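**Strategy.** The butenolide ring is numbered O1, C2 (lactone C=O), C3 (bearing CH3), C4 (bearing CO2H), C5 (stereocentre). The route rests on reading O1–C2(=O) as a carbon dioxide unit and C3–C4–C5 as a three-carbon ambiphile: an alkenyl nucleophile at C3 and an sp3 electrophile at C5, held cis across C3=C4. In one operation an alkenylmagnesium at C3 captures CO2 (C2–C3) and the resulting carboxylate displaces a C5 mesylate with inversion (O1–C5), closing the ring and fixing (R)-C5. The precursor is an (S)-configured (E)-β-iodo Baylis–Hillman-type mesylate, built from tert-butyl but-2-ynoate and a C16 aldehyde by a titanium alkyne–aldehyde coupling, then ketone reduction.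

Key step: step 8

Remark: the given configuration corresponds to (R) at C5; ω-pentadecalactone and tert-butyl but-2-ynoate are taken as commercial.

**Step 1**
Reactants: 1 ω-pentadecalactone (oxacyclohexadecan-2-one)
Product: 3 16-hydroxyhexadecan-2-one, via Weinreb amide 2 (not isolated)
Conditions: MeNH(OMe)·HCl, iPrMgCl, THF, −15 °C; then MeMgBr, 0 °C; aq. NH4Cl
Reagents that add atoms: methylmagnesium bromide, C[Mg]Br
Why: Magnesium amide aminolysis of the lactone gives the Weinreb amide, and the Weinreb ketone synthesis should then stop at the methyl ketone because the magnesium chelate of the tetrahedral adduct survives until work-up.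

**Step 2**
Reactants: 3 16-hydroxyhexadecan-2-one
Product: 4 14-(2-methyl-1,3-dioxolan-2-yl)tetradecan-1-ol
Conditions: ethylene glycol, p-TsOH (cat.), toluene, reflux, Dean–Stark trap
Reagents that add atoms: ethylene glycol, OCCO
Why: Acid-catalysed ketalisation driven by azeotropic removal of water masks the methyl ketone against the later organometallic and hydride steps, the primary alcohol being unaffected.

**Step 3**
Reactants: 4 14-(2-methyl-1,3-dioxolan-2-yl)tetradecan-1-ol
Product: 5 14-(2-methyl-1,3-dioxolan-2-yl)tetradecanal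
Conditions: TEMPO (cat.), PhI(OAc)2, CH2Cl2, rt
Reagents that add atoms: none
Why: TEMPO-catalysed oxoammonium oxidation with PhI(OAc)2 as terminal oxidant should stop at the aldehyde, and the anhydrous, weakly acidic medium should leave the dioxolane intact.

**Step 4**
Reactants: 5 14-(2-methyl-1,3-dioxolan-2-yl)tetradecanal; 6 tert-butyl but-2-ynoate
Product: 9 tert-butyl (E)-2-[1-hydroxy-14-(2-methyl-1,3-dioxolan-2-yl)tetradecyl]-3-iodobut-2-enoate (racemic), via titanacyclopropene 7 (not isolated), via oxatitanacyclopentene 8 (not isolated)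
Conditions: 6, Ti(OiPr)4, iPrMgCl (2 equiv), Et2O, −78 to −50 °C; then 5, −78 °C; then I2, −78 to 0 °C; aq. NaHCO3/Na2S2O3
Reagents that add atoms: iodine, II
Why: Alkyne–aldehyde coupling through a low-valent titanium alkyne complex: the titanacyclopropene should add the aldehyde at its ester-bearing carbon (the Ti–C bond with titanium enolate character) to give a five-membered oxatitanacycle whose remaining Ti–C3 bond is necessarily cis to the new carbinol carbon, so iodinolysis with retention should give the (E)-β-iodo Baylis–Hillman-type alcohol; the carbinol centre forms racemic and is corrected in steps 5 and 6.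

**Step 5**
Reactants: 9 tert-butyl (E)-2-[1-hydroxy-14-(2-methyl-1,3-dioxolan-2-yl)tetradecyl]-3-iodobut-2-enoate (racemic)
Product: 10 tert-butyl (E)-3-iodo-2-[14-(2-methyl-1,3-dioxolan-2-yl)tetradecanoyl]but-2-enoate
Conditions: Dess–Martin periodinane, NaHCO3 (solid buffer), CH2Cl2, 0 °C to rt
Reagents that add atoms: none
Why: Dess–Martin oxidation of the hindered allylic alcohol under buffered, non-nucleophilic conditions erases the racemic centre, and the tetrasubstituted alkene, which has no α-hydrogen, should keep its geometry.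

**Step 6**
Reactants: 10 tert-butyl (E)-3-iodo-2-[14-(2-methyl-1,3-dioxolan-2-yl)tetradecanoyl]but-2-enoate
Product: 11 tert-butyl (E)-2-[(1S)-1-hydroxy-14-(2-methyl-1,3-dioxolan-2-yl)tetradecyl]-3-iodobut-2-enoate
Conditions: (R)-2-methyl-CBS-oxazaborolidine (20 mol%), catecholborane, toluene, −78 °C
Reagents that add atoms: none
Why: Corey–Bakshi–Shibata reduction: with the tetrasubstituted alkenyl group as the large and the n-alkyl chain as the small ketone substituent, the (R)-catalyst should deliver hydride to the face that gives the (S)-carbinol (same sense as acetophenone to (S)-1-phenylethanol).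

**Step 7**
Reactants: 11 tert-butyl (E)-2-[(1S)-1-hydroxy-14-(2-methyl-1,3-dioxolan-2-yl)tetradecyl]-3-iodobut-2-enoate
Product: 12 tert-butyl (E)-3-iodo-2-[(1S)-1-(methanesulfonyloxy)-14-(2-methyl-1,3-dioxolan-2-yl)tetradecyl]but-2-enoate
Conditions: Ms2O, Et3N, CH2Cl2, −20 °C; used without delay
Reagents that add atoms: methanesulfonic anhydride, CS(=O)(=O)OS(C)(=O)=O
Why: O-Sulfonylation leaves the C–O bond of the stereocentre untouched (retention), the chloride-free anhydride avoids substitution by chloride, and the ester on C4 disfavours ionisation of the allylic mesylate.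

**Step 8**
Reactants: 12 tert-butyl (E)-3-iodo-2-[(1S)-1-(methanesulfonyloxy)-14-(2-methyl-1,3-dioxolan-2-yl)tetradecyl]but-2-enoate
Product: 15 tert-butyl (2R)-4-methyl-2-[13-(2-methyl-1,3-dioxolan-2-yl)tridecyl]-5-oxo-2,5-dihydrofuran-3-carboxylate, via alkenylmagnesium chloride 13 (not isolated), via magnesium carboxylate 14 (not isolated)
Conditions: iPrMgCl·LiCl (1.05 equiv), THF, −78 to −40 °C; then dry CO2 (excess), −40 °C to rt; DMPU, 40 °C if closure is slow
Reagents that add atoms: carbon dioxide, O=C=O
Why: Iodine–magnesium exchange proceeds with retention of alkene geometry and places magnesium on C3 cis to C5; this alkenyl Grignard reagent adds to CO2 (C2–C3 bond), and the carboxylate, locked next to C5 by the C3=C4 double bond, displaces the mesylate intramolecularly on warming (O1–C5 bond). The closest known reaction types are the carboxylation of ester-bearing alkenylmagnesium reagents made by halogen–magnesium exchange and the classical closure of (Z)-γ-halo- or γ-sulfonyloxy-enoates to butenolides. The butenolide ring closes in the 5-exo-tet mode. C5 is set by stereospecific SN2 inversion, so the (S)-mesylate should give (R)-C5, the controlling element being the substrate configuration from step 6. The step needs exchange at C–I to outrun attack on the ester and the mesylate (low temperature, one equivalent of reagent, excess CO2 to quench residual Grignard reagent) and needs substitution without ionisation, which the electron-poor carbon C4 secures; the C4 ester cannot compete because it would have to close a four-membered ring.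

**Step 9**
Reactants: 15 tert-butyl (2R)-4-methyl-2-[13-(2-methyl-1,3-dioxolan-2-yl)tridecyl]-5-oxo-2,5-dihydrofuran-3-carboxylate
Product: 16 isomuronic acid, (2R)-4-methyl-5-oxo-2-(14-oxopentadecyl)-2,5-dihydrofuran-3-carboxylic acid
Conditions: TFA, CH2Cl2, H2O (5%), 0 °C to rt
Reagents that add atoms: water, O
Why: Acidolysis removes the tert-butyl ester as 2-methylpropene and the aqueous acid hydrolyses the dioxolane in the same pot; the butenolide and its C5 centre are stable to acid, and base is avoided because C5–H is vinylogously acidic.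

**Compound list**
1 | ω-pentadecalactone (oxacyclohexadecan-2-one) | O=C1CCCCCCCCCCCCCCO1 | starting material
2 | 15-hydroxy-N-methoxy-N-methylpentadecanamide (Weinreb amide) | CON(C)C(=O)CCCCCCCCCCCCCCO | intermediate
3 | 16-hydroxyhexadecan-2-one | CC(=O)CCCCCCCCCCCCCCO | intermediate
4 | 14-(2-methyl-1,3-dioxolan-2-yl)tetradecan-1-ol | CC1(CCCCCCCCCCCCCCO)OCCO1 | intermediate
5 | 14-(2-methyl-1,3-dioxolan-2-yl)tetradecanal | CC1(CCCCCCCCCCCCCC=O)OCCO1 | intermediate
6 | tert-butyl but-2-ynoate | CC#CC(=O)OC(C)(C)C | starting material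
7 | titanacyclopropene: Ti(OiPr)2 complex of 6 | CC1=C(C(=O)OC(C)(C)C)[Ti]1(OC(C)C)OC(C)C | intermediate
8 | oxatitanacyclopentene: 2,2-diisopropoxy-1-oxa-2-titanacyclopent-3-ene with CH3 on C3, CO2tBu on C4 and the ketal chain on C5 | CC1=C(C(=O)OC(C)(C)C)C(CCCCCCCCCCCCCC2(C)OCCO2)O[Ti]1(OC(C)C)OC(C)C | intermediate
9 | tert-butyl (E)-2-[1-hydroxy-14-(2-methyl-1,3-dioxolan-2-yl)tetradecyl]-3-iodobut-2-enoate (racemic) | C/C(I)=C(\C(=O)OC(C)(C)C)C(O)CCCCCCCCCCCCCC1(C)OCCO1 | intermediate
10 | tert-butyl (E)-3-iodo-2-[14-(2-methyl-1,3-dioxolan-2-yl)tetradecanoyl]but-2-enoate | C/C(I)=C(\C(=O)OC(C)(C)C)C(=O)CCCCCCCCCCCCCC1(C)OCCO1 | intermediate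
11 | tert-butyl (E)-2-[(1S)-1-hydroxy-14-(2-methyl-1,3-dioxolan-2-yl)tetradecyl]-3-iodobut-2-enoate | C/C(I)=C(\C(=O)OC(C)(C)C)[C@@H](O)CCCCCCCCCCCCCC1(C)OCCO1 | intermediate
12 | tert-butyl (E)-3-iodo-2-[(1S)-1-(methanesulfonyloxy)-14-(2-methyl-1,3-dioxolan-2-yl)tetradecyl]but-2-enoate | C/C(I)=C(\C(=O)OC(C)(C)C)[C@@H](OS(C)(=O)=O)CCCCCCCCCCCCCC1(C)OCCO1 | intermediate
13 | alkenylmagnesium chloride: 12 with MgCl in place of iodine on C3, geometry retained | C/C([Mg]Cl)=C(\C(=O)OC(C)(C)C)[C@@H](OS(C)(=O)=O)CCCCCCCCCCCCCC1(C)OCCO1 | intermediate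
14 | chloromagnesium (E)-3-(tert-butoxycarbonyl)-2-methyl-4-(methanesulfonyloxy)alk-2-enoate: 12 with CO2MgCl in place of iodine on C3, (4S) | C/C(C(=O)O[Mg]Cl)=C(\C(=O)OC(C)(C)C)[C@@H](OS(C)(=O)=O)CCCCCCCCCCCCCC1(C)OCCO1 | intermediate
15 | tert-butyl (2R)-4-methyl-2-[13-(2-methyl-1,3-dioxolan-2-yl)tridecyl]-5-oxo-2,5-dihydrofuran-3-carboxylate | CC1(CCCCCCCCCCCCC[C@H]2OC(=O)C(C)=C2C(=O)OC(C)(C)C)OCCO1 | intermediate
16 | isomuronic acid, (2R)-4-methyl-5-oxo-2-(14-oxopentadecyl)-2,5-dihydrofuran-3-carboxylic acid | CC(=O)CCCCCCCCCCCCC[C@H]1OC(=O)C(C)=C1C(=O)O | target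

**Step count.** Total: 9 steps. Longest linear sequence: 9 steps (1 to 16).

**Steps most likely to fail**

Step 8. The alkenylmagnesium may be quenched before it meets CO2, by proton transfer from the mesyl methyl group or by attack at sulfur, and a sluggish magnesium carboxylate may allow elimination instead of ring closure. The fallback sets out from 12 and comes back at 15, forming the two bonds in two stages by known chemistry. Alkoxycarbonylation of the alkenyl iodide under zerovalent palladium catalysis (Pd(PPh3)4, CO 1 atm, 2-(trimethylsilyl)ethanol, iPr2NEt, DMF, 50 °C) should give the silylethyl diester, 4-tert-butyl 1-[2-(trimethylsilyl)ethyl] (E)-2-methyl-3-[(1S)-1-(methanesulfonyloxy)-14-(2-methyl-1,3-dioxolan-2-yl)tetradecyl]but-2-enedioate F1. CsF in DMF at rt then removes the silylethyl group, and the carboxylate set free (the anion of 14) closes onto C5 with inversion to give 15.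

Step 4. The aldehyde may insert at the wrong carbon of the titanium alkyne complex, or the low-valent titanium may attack the ester or couple the aldehyde reductively. The fallback sets out from 5 and 6 and comes back at 9: an MgI2-promoted three-component iodo-aldol (halo-aldol) reaction in CH2Cl2, in which iodide adds in conjugate fashion to the ynoate and the metal enolate so formed adds to the aldehyde. This should give 9 together with its geometric isomer, tert-butyl (Z)-2-[1-hydroxy-14-(2-methyl-1,3-dioxolan-2-yl)tetradecyl]-3-iodobut-2-enoate F2, which is removed by chromatography.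

Step 6. Facial selectivity may be poor if the two ketone substituents are less well differentiated than assumed, and the electrophilic β-iodo enone 10 may lose its alkene geometry by addition–elimination before it is reduced. The fallback sets out from racemic 9 and comes back at 11 without passing through 10: acylative kinetic resolution with a chiral isothiourea catalyst (HyperBTM, isobutyric anhydride, iPr2NEt, CHCl3, 0 °C). The catalyst enantiomer that acylates the (R)-alcohol is chosen, so that this enantiomer is removed as tert-butyl (E)-3-iodo-2-[(1R)-1-(2-methylpropanoyloxy)-14-(2-methyl-1,3-dioxolan-2-yl)tetradecyl]but-2-enoate F3 and the unreacted (S)-alcohol 11 is carried on.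

**Further compounds**
F1 | step 8 | 4-tert-butyl 1-[2-(trimethylsilyl)ethyl] (E)-2-methyl-3-[(1S)-1-(methanesulfonyloxy)-14-(2-methyl-1,3-dioxolan-2-yl)tetradecyl]but-2-enedioate | C/C(C(=O)OCC[Si](C)(C)C)=C(\C(=O)OC(C)(C)C)[C@@H](OS(C)(=O)=O)CCCCCCCCCCCCCC1(C)OCCO1
F2 | step 4 | tert-butyl (Z)-2-[1-hydroxy-14-(2-methyl-1,3-dioxolan-2-yl)tetradecyl]-3-iodobut-2-enoate (racemic) | C/C(I)=C(/C(=O)OC(C)(C)C)C(O)CCCCCCCCCCCCCC1(C)OCCO1
F3 | step 6 | tert-butyl (E)-3-iodo-2-[(1R)-1-(2-methylpropanoyloxy)-14-(2-methyl-1,3-dioxolan-2-yl)tetradecyl]but-2-enoate | C/C(I)=C(\C(=O)OC(C)(C)C)[C@H](OC(=O)C(C)C)CCCCCCCCCCCCCC1(C)OCCO1
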